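**Retrosynthetic overview**
- Feature: ring B carries at C8 an axial tertiary oxygen syn to the axial C20 methyl on C10, with C17 (the aldehyde carbon) equatorial. The equatorial C9 side chain lies on the same face, and the 8(17)-methylene of andrographolide already holds C17.
- Target ⇒ 8,17-epoxide (masked hydroxy aldehyde; opened by hydroxide at C17, then C17 oxidation and desilylation) carrying the 13Z enoate, which is built from a C12 iodide by acetylide alkylation, carboxylation and Me2CuLi addition.
- 8,17-Epoxide ⇐ cis-fused 17-iodo-12,8-lactone (methoxide relay) ⇐ iodolactonisation of the 8(17)-en-12-oic acid, which forms the C8–O bond and sets C8.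
- Acid ⇐ andrographolide (supplies C3, C5, C9, C10) by C12=C13 cleavage, C19 deoxygenation and C3 silylation.
- Ring order: rings A and B come from the chiral pool. The only ring closed is the temporary γ-lactone (step 9), relayed to the spiro-epoxide (step 10) and opened in step 17.

Key step: step 9

Remark: labdane numbering is used (C17 = exocyclic carbon on C8, C20 = methyl on C10). C3, C5, C9 and C10 of the target have the configuration of natural andrographolide, so only C8 and the C13=C14 geometry have to be set.

**Step 1**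
Reactants: 1 andrographolide
Product: 2 3,19-O-isopropylideneandrographolide
Conditions: 2,2-dimethoxypropane, PPTS (cat.), toluene–DMSO, 80 °C
Reagents that add atoms: 2,2-dimethoxypropane COC(C)(C)OC
Why: Acid-catalysed transketalisation closes the six-membered acetonide on the 1,3-related C3 and C19 hydroxyls only, the C14 hydroxyl having no partner, and no stereocentre is touched.

**Step 2**
Reactants: 2 3,19-O-isopropylideneandrographolide
Product: 3 3,19-isopropylidenedioxy-13,14,15,16-tetranor-ent-labd-8(17)-en-12-al
Conditions: KMnO4 (1.4 equiv), MgSO4, THF–H2O, −10 °C; aq. NaHSO3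
Reagents that add atoms: potassium permanganate [K+].[O-][Mn](=O)(=O)=O
Why: Permanganate oxidative cleavage (cycloaddition, then fragmentation of the manganate ester) should take the conjugated, electron-poor C12=C13 alkene faster than the isolated, hindered 8(17)-methylene at low temperature, MgSO4 keeps the medium near neutral for the enolisable aldehyde, and any C12 acid from over-oxidation converges in step 3.

**Step 3**
Reactants: 3 C12 aldehyde acetonide
Product: 4 3,19-isopropylidenedioxy-13,14,15,16-tetranor-ent-labd-8(17)-en-12-oic acid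
Conditions: NaClO2, NaH2PO4, 2-methyl-2-butene, t-BuOH–H2O, 0 °C to rt (crude 3 used at once)
Reagents that add atoms: sodium chlorite [Na+].[O-]Cl=O
Why: Pinnick oxidation converts only the aldehyde, 2-methyl-2-butene takes up the hypochlorous acid that would otherwise attack the 8(17)-alkene, and the buffered pH spares the acetonide.

**Step 4**
Reactants: 4 C12 acid acetonide
Product: 6 methyl 3,19-dihydroxy-13,14,15,16-tetranor-ent-labd-8(17)-en-12-oate, via acetonide methyl ester 5 (not isolated)
Conditions: TMSCHN2, toluene–MeOH, 0 °C; AcOH quench; then PPTS, MeOH, 40 °C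
Reagents that add atoms: (trimethylsilyl)diazomethane C[Si](C)(C)C=[N+]=[N-]
Why: Diazoalkane O-methylation masks the carboxyl group against activation in step 5, and acid-catalysed methanolysis of the 1,3-dioxane acetonide in the same flask frees the diol under conditions too mild to protonate the 8(17)-alkene.

**Step 5**
Reactants: 6 diol methyl ester
Product: 7 methyl 3-hydroxy-19-iodo-13,14,15,16-tetranor-ent-labd-8(17)-en-12-oate
Conditions: PPh3, imidazole, I2 (premixed), toluene, 80 °C
Reagents that add atoms: iodine II
Why: Appel-type (Garegg–Samuelsson) iodination displaces the primary C19 oxyphosphonium by iodide (a slow neopentyl SN2, hence the heat), while the more hindered secondary C3 hydroxyl next to quaternary C4 should remain, and C4 is not a reacting centre.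

**Step 6**
Reactants: 7 19-iodide
Product: 8 methyl 3-hydroxy-13,14,15,16-tetranor-ent-labd-8(17)-en-12-oate
Conditions: Bu3SnH, AIBN (cat.), toluene, 80 °C
Reagents that add atoms: none
Why: Radical chain dehalogenation is insensitive to the neopentyl hindrance, and the C19 radical should be reduced by the stannane before it can reach the remote alkene, leaving the C4 gem-dimethyl group.

**Step 7**
Reactants: 8 hydroxy ester
Product: 9 methyl 3-(tert-butyldimethylsilyloxy)-13,14,15,16-tetranor-ent-labd-8(17)-en-12-oate
Conditions: TBSOTf, 2,6-lutidine, CH2Cl2, 0 °C to rt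
Reagents that add atoms: tert-butyldimethylsilyl triflate CC(C)(C)[Si](C)(C)OS(=O)(=O)C(F)(F)F
Why: Silylation with the silyl triflate is reactive enough for the hindered equatorial C3 hydroxyl, and the hindered base does not enolise the ester.

**Step 8**
Reactants: 9 silyl ether ester
Product: 10 3-(tert-butyldimethylsilyloxy)-13,14,15,16-tetranor-ent-labd-8(17)-en-12-oic acid
Conditions: LiOH, THF–MeOH–H2O, 40 °C; 1 M HCl to pH 4, 0 °C
Reagents that add atoms: lithium hydroxide [Li+].[OH-]
Why: Saponification of the unhindered primary ester leaves the base-stable silyl ether, and the cold, weakly acidic work-up avoids proton-initiated lactonisation of the γ,δ-unsaturated acid.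

**Step 9**
Reactants: 10 8(17)-en-12-oic acid
Product: 11 3-(tert-butyldimethylsilyloxy)-17-iodo-13,14,15,16-tetranor-ent-labdan-12,8-olide (cis-fused; C8–O axial and syn to C20)
Conditions: I2, NaHCO3, MeCN–H2O, 0 °C, dark; aq. Na2S2O3
Reagents that add atoms: iodine II
Why: Iodine adds reversibly to the C8=C17 methylene, and only the iodonium ion on the ring B face anti to the axial C20 methyl is intercepted, because the carboxylate on the equatorial C9 arm can then reach C8 in an anti addition from the C20 face; the closest known reaction type is the iodolactonisation of γ,δ-unsaturated acids. The γ-lactone (O, C12, C11, C9, C8) closes in the 5-exo-trig mode at the tertiary carbon C8, so that C8–O and C17–I are formed and C17 is left as a primary iodide. The one new stereocentre, C8, is controlled by the substrate: the fixed configuration at C9 holds the nucleophile on the C20 face and the anti course of the addition puts iodine on the other face, which gives the cis-fused lactone with the C8–O bond axial and syn to C20. The step needs facial selectivity at C8 and Markovnikov regioselectivity; the first comes from the shielding by C20 together with the tether, the second from the better stabilisation of positive charge at the tertiary C8 and from the strain of the 6-endo alternative. The epimeric trans-fused lactone would put the CH2I group axial and 1,3 to C20, so kinetic and equilibrating conditions should point to the same product. The C3 silyl ether and the rest of the skeleton are inert to iodine and bicarbonate at 0 °C.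

**Step 10**
Reactants: 11 iodolactone
Product: 13 methyl 8,17-epoxy-3-(tert-butyldimethylsilyloxy)-13,14,15,16-tetranor-ent-labdan-12-oate (epoxide oxygen syn to C20), via iodohydrin methyl ester 12 (not isolated)
Conditions: NaOMe, MeOH, 0 °C to rt
Reagents that add atoms: sodium methoxide [Na+].[O-]C
Why: Methanolysis of the lactone frees the C8 alkoxide, which displaces the adjacent C17 iodide in an intramolecular Williamson closure (3-exo-tet), so the C8–O bond of step 9 is kept with retention.

**Step 11**
Reactants: 13 epoxy ester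
Product: 14 8,17-epoxy-3-(tert-butyldimethylsilyloxy)-13,14,15,16-tetranor-ent-labdan-12-ol
Conditions: i-Bu2AlH (2.5 equiv), CH2Cl2, −78 to −40 °C; aq. potassium sodium tartrate
Reagents that add atoms: none
Why: Hydride reduction of the ester to the primary alcohol is much faster at low temperature than opening of the hindered 2,2-disubstituted epoxide, and the neutral work-up avoids acid-catalysed cyclisation of the C12 hydroxyl onto C8.

**Step 12**
Reactants: 14 epoxy alcohol
Product: 15 8,17-epoxy-12-iodo-3-(tert-butyldimethylsilyloxy)-13,14,15,16-tetranor-ent-labdane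
Conditions: PPh3, imidazole, I2, CH2Cl2, 0 °C
Reagents that add atoms: iodine II
Why: Appel-type iodination of the unhindered primary alcohol is fast at 0 °C, and the imidazole buffer keeps the epoxide intact, as is usual for epoxy alcohols under these conditions.

**Step 13**
Reactants: 15 epoxy iodide; 16 ethynyltrimethylsilane
Product: 17 8,17-epoxy-3-(tert-butyldimethylsilyloxy)-14-(trimethylsilyl)-15,16-dinor-ent-labd-13-yne
Conditions: 16, n-BuLi, THF, −78 °C; then 15, DMPU, −78 to 0 °C
Reagents that add atoms: ethynyltrimethylsilane C#C[Si](C)(C)C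
Why: SN2 alkylation of the lithium acetylide by the primary iodide forms the C12–C13 bond, the silyl cap prevents double alkylation, and without a Lewis acid the acetylide should not open the hindered epoxide at this temperature.

**Step 14**
Reactants: 17 silyl alkyne
Product: 18 8,17-epoxy-3-(tert-butyldimethylsilyloxy)-15,16-dinor-ent-labd-13-yne
Conditions: K2CO3 (cat.), MeOH, rt
Reagents that add atoms: none
Why: Base-catalysed methanolysis cleaves only the alkynyl C–Si bond, the alkyl silyl ether and the epoxide being inert to carbonate in methanol at rt.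

**Step 15**
Reactants: 18 terminal alkyne; 19 methyl chloroformate
Product: 21 methyl 8,17-epoxy-3-(tert-butyldimethylsilyloxy)-16-nor-ent-labd-13-yn-15-oate, via lithium acetylide 20 (not isolated)
Conditions: n-BuLi, THF, −78 °C; then 19, −78 to −20 °C
Reagents that add atoms: methyl chloroformate COC(=O)Cl
Why: Deprotonation of the terminal alkyne and C-acylation of the acetylide by the chloroformate install C15, and the epoxide does not react with the organolithium at −78 °C.

**Step 16**
Reactants: 21 ynoate
Product: 23 methyl (13Z)-8,17-epoxy-3-(tert-butyldimethylsilyloxy)-ent-labd-13-en-15-oate, via alkenylcuprate 22 (not isolated)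
Conditions: Me2CuLi (from MeLi and CuI), THF, −78 °C; MeOH then aq. NH4Cl, −78 °C
Reagents that add atoms: lithium dimethylcuprate [Li+].C[Cu-]C
Why: Conjugate syn-carbocupration of the ynoate places the new methyl group (C16) and copper on the same side of C13=C14, and protonation with retention at −78 °C, before the alkenylcuprate can equilibrate through the allenolate, gives the 13Z enoate while the epoxide is too slow to be opened by the cuprate.

**Step 17**
Reactants: 23 Z-enoate epoxide
Product: 25 (13Z)-8,17-dihydroxy-3-(tert-butyldimethylsilyloxy)-ent-labd-13-en-15-oic acid, via lithium carboxylate 24 (not isolated)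
Conditions: LiOH, THF–MeOH–H2O, rt; then KOH, DMSO–H2O, 90 °C; 1 M HCl to pH 4, 0 °C
Reagents that add atoms: lithium hydroxide [Li+].[OH-]; potassium hydroxide [K+].[OH-]
Why: Saponification first turns the enoate into a carboxylate that resists γ-deprotonation (so the Z geometry should hold), and hydroxide then opens the epoxide by SN2 attack at the primary C17, which leaves the C8–O bond and the C8 configuration untouched.

**Step 18**
Reactants: 25 dihydroxy acid
Product: 26 (13Z)-8-hydroxy-17-oxo-3-(tert-butyldimethylsilyloxy)-ent-labd-13-en-15-oic acid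
Conditions: IBX, DMSO, rt
Reagents that add atoms: none
Why: IBX oxidation takes the primary C17 alcohol to the aldehyde without cleaving the 1,2-diol, cannot touch the tertiary C8 carbinol, tolerates the free acid, and gives an aldehyde with no α-hydrogen.

**Step 19**
Reactants: 26 silyl-protected hydroxy aldehyde
Product: 27 (13Z)-3,8-dihydroxy-17-oxo-ent-labd-13-en-15-oic acid (target)
Conditions: 48% aq. HF, MeCN, rt
Reagents that add atoms: none
Why: Acidic fluoride desilylation removes the hindered secondary silyl ether under non-basic conditions, so the α-hydroxy aldehyde should not undergo α-ketol rearrangement and the Z-enoic acid should not isomerise.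

**Compound list**
1 | andrographolide | O=C1OC[C@@H](O)/C1=C\C[C@H]1[C@]2(C)CC[C@@H](O)[C@@](C)(CO)[C@H]2CCC1=C | starting material
2 | 3,19-O-isopropylideneandrographolide | O=C1OC[C@@H](O)/C1=C\C[C@H]1[C@]2(C)CC[C@H]3OC(C)(C)OC[C@@]3(C)[C@H]2CCC1=C | intermediate
3 | 3,19-isopropylidenedioxy-13,14,15,16-tetranor-ent-labd-8(17)-en-12-al | O=CC[C@H]1[C@]2(C)CC[C@H]3OC(C)(C)OC[C@@]3(C)[C@H]2CCC1=C | intermediate
4 | 3,19-isopropylidenedioxy-13,14,15,16-tetranor-ent-labd-8(17)-en-12-oic acid | OC(=O)C[C@H]1[C@]2(C)CC[C@H]3OC(C)(C)OC[C@@]3(C)[C@H]2CCC1=C | intermediate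
5 | methyl ester of 4 (not isolated) | COC(=O)C[C@H]1[C@]2(C)CC[C@H]3OC(C)(C)OC[C@@]3(C)[C@H]2CCC1=C | intermediate
6 | methyl 3,19-dihydroxy-13,14,15,16-tetranor-ent-labd-8(17)-en-12-oate | COC(=O)C[C@H]1[C@]2(C)CC[C@@H](O)[C@@](C)(CO)[C@H]2CCC1=C | intermediate
7 | methyl 3-hydroxy-19-iodo-13,14,15,16-tetranor-ent-labd-8(17)-en-12-oate | COC(=O)C[C@H]1[C@]2(C)CC[C@@H](O)[C@@](C)(CI)[C@H]2CCC1=C | intermediate
8 | methyl 3-hydroxy-13,14,15,16-tetranor-ent-labd-8(17)-en-12-oate | COC(=O)C[C@H]1[C@]2(C)CC[C@@H](O)C(C)(C)[C@H]2CCC1=C | intermediate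
9 | methyl 3-(tert-butyldimethylsilyloxy)-13,14,15,16-tetranor-ent-labd-8(17)-en-12-oate | COC(=O)C[C@H]1[C@]2(C)CC[C@@H](O[Si](C)(C)C(C)(C)C)C(C)(C)[C@H]2CCC1=C | intermediate
10 | 3-(tert-butyldimethylsilyloxy)-13,14,15,16-tetranor-ent-labd-8(17)-en-12-oic acid (key-step precursor) | OC(=O)C[C@H]1[C@]2(C)CC[C@@H](O[Si](C)(C)C(C)(C)C)C(C)(C)[C@H]2CCC1=C | intermediate
11 | cis-fused 17-iodo-12,8-lactone, C8–O axial and syn to C20 (key-step product) | O=C1C[C@H]2[C@]3(C)CC[C@@H](O[Si](C)(C)C(C)(C)C)C(C)(C)[C@H]3CC[C@@]2(CI)O1 | intermediate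
12 | methyl 8-hydroxy-17-iodo-3-(tert-butyldimethylsilyloxy)-13,14,15,16-tetranor-ent-labdan-12-oate (not isolated) | COC(=O)C[C@H]1[C@]2(C)CC[C@@H](O[Si](C)(C)C(C)(C)C)C(C)(C)[C@H]2CC[C@]1(O)CI | intermediate
13 | methyl 8,17-epoxy-3-(tert-butyldimethylsilyloxy)-13,14,15,16-tetranor-ent-labdan-12-oate, epoxide oxygen syn to C20 | COC(=O)C[C@H]1[C@]2(C)CC[C@@H](O[Si](C)(C)C(C)(C)C)C(C)(C)[C@H]2CC[C@]13CO3 | intermediate
14 | 8,17-epoxy-3-(tert-butyldimethylsilyloxy)-13,14,15,16-tetranor-ent-labdan-12-ol | OCC[C@H]1[C@]2(C)CC[C@@H](O[Si](C)(C)C(C)(C)C)C(C)(C)[C@H]2CC[C@]13CO3 | intermediate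
15 | 8,17-epoxy-12-iodo-3-(tert-butyldimethylsilyloxy)-13,14,15,16-tetranor-ent-labdane | ICC[C@H]1[C@]2(C)CC[C@@H](O[Si](C)(C)C(C)(C)C)C(C)(C)[C@H]2CC[C@]13CO3 | intermediate
16 | ethynyltrimethylsilane | C#C[Si](C)(C)C | starting material
17 | 8,17-epoxy-3-(tert-butyldimethylsilyloxy)-14-(trimethylsilyl)-15,16-dinor-ent-labd-13-yne | C[Si](C)(C)C#CCC[C@H]1[C@]2(C)CC[C@@H](O[Si](C)(C)C(C)(C)C)C(C)(C)[C@H]2CC[C@]13CO3 | intermediate
18 | 8,17-epoxy-3-(tert-butyldimethylsilyloxy)-15,16-dinor-ent-labd-13-yne | C#CCC[C@H]1[C@]2(C)CC[C@@H](O[Si](C)(C)C(C)(C)C)C(C)(C)[C@H]2CC[C@]13CO3 | intermediate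
19 | methyl chloroformate | COC(=O)Cl | starting material
20 | lithium acetylide of 18 (not isolated) | [Li]C#CCC[C@H]1[C@]2(C)CC[C@@H](O[Si](C)(C)C(C)(C)C)C(C)(C)[C@H]2CC[C@]13CO3 | intermediate
21 | methyl 8,17-epoxy-3-(tert-butyldimethylsilyloxy)-16-nor-ent-labd-13-yn-15-oate | COC(=O)C#CCC[C@H]1[C@]2(C)CC[C@@H](O[Si](C)(C)C(C)(C)C)C(C)(C)[C@H]2CC[C@]13CO3 | intermediate
22 | lithium methyl(alkenyl)cuprate from syn addition to 21, copper on C14 cis to the C16 methyl (not isolated) | [Li+].C[Cu-]/C(C(=O)OC)=C(\C)CC[C@H]1[C@]2(C)CC[C@@H](O[Si](C)(C)C(C)(C)C)C(C)(C)[C@H]2CC[C@]13CO3 | intermediate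
23 | methyl (13Z)-8,17-epoxy-3-(tert-butyldimethylsilyloxy)-ent-labd-13-en-15-oate | C/C(=C/C(=O)OC)CC[C@H]1[C@]2(C)CC[C@@H](O[Si](C)(C)C(C)(C)C)C(C)(C)[C@H]2CC[C@]13CO3 | intermediate
24 | lithium (13Z)-8,17-epoxy-3-(tert-butyldimethylsilyloxy)-ent-labd-13-en-15-oate (not isolated) | C/C(=C/C(=O)[O-])CC[C@H]1[C@]2(C)CC[C@@H](O[Si](C)(C)C(C)(C)C)C(C)(C)[C@H]2CC[C@]13CO3.[Li+] | intermediate
25 | (13Z)-8,17-dihydroxy-3-(tert-butyldimethylsilyloxy)-ent-labd-13-en-15-oic acid | C/C(=C/C(=O)O)CC[C@H]1[C@]2(C)CC[C@@H](O[Si](C)(C)C(C)(C)C)C(C)(C)[C@H]2CC[C@]1(O)CO | intermediate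
26 | (13Z)-8-hydroxy-17-oxo-3-(tert-butyldimethylsilyloxy)-ent-labd-13-en-15-oic acid | C/C(=C/C(=O)O)CC[C@H]1[C@]2(C)CC[C@@H](O[Si](C)(C)C(C)(C)C)C(C)(C)[C@H]2CC[C@]1(O)C=O | intermediate
27 | (13Z)-3,8-dihydroxy-17-oxo-ent-labd-13-en-15-oic acid (CNP0273710.1) | C/C(=C/C(=O)O)CC[C@H]1[C@]2(C)CC[C@@H](O)C(C)(C)[C@H]2CC[C@]1(O)C=O | target

**Step count and risk**
Total step count: 19. Longest linear sequence: 19 steps (from andrographolide; 16 and 19 are bought).

Steps most likely to fail:

1. Step 9 (key step). The iodonium ion might be opened in a competing mode (6-endo closure, or attack from the other face), or the addition might revert during work-up, which would erode the configuration at C8. The fallback sets out from 10 and replaces halocyclisation by epoxidation and invertive epoxide opening. mCPBA with NaHCO3 in CH2Cl2 at 0 °C should epoxidise the methylene from the open face anti to C20 and give the epimeric 8,17-epoxy acid F1. With catalytic CSA in CH2Cl2 the carboxyl group should open this epoxide at the tertiary C8 with inversion (5-exo), which places the lactone oxygen on the C20 face and gives the 17-hydroxy-12,8-lactone F2. MsCl and Et3N would give the mesylate F3, and NaOMe in MeOH would open the lactone and close the epoxide by displacement of the mesylate. The fallback comes back to the route at 13.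

2. Step 17. SN2 opening at the neopentyl-type C17 may be sluggish, and forcing conditions could bring Z-to-E isomerisation or loss of the silyl ether. The fallback sets out from 17 and opens the epoxide before the enoate exists. KOH in DMSO–H2O at 90 °C should cleave the alkynylsilane and open the epoxide to the 8,17-diol alkyne F4. 2,2-Dimethoxypropane with PPTS would give the 8,17-acetonide F5. n-BuLi then 19 would give the ynoate F6, and Me2CuLi at −78 °C the Z-enoate F7. LiOH would give the acid F8, and 80% aqueous AcOH at 40 °C should remove the acetonide while the C3 silyl ether stays. The fallback comes back to the route at 25.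

3. Step 2. Permanganate may not discriminate well enough between the two alkenes, so that the 8(17)-methylene is oxidised as well. The fallback sets out from 2 and uses a nucleophilic oxidant that cannot touch the isolated alkene. Lithium tert-butyl peroxide (t-BuOOH, n-BuLi, THF, −20 °C; Weitz–Scheffer-type epoxidation) should give the 12,13-epoxide F9 as a mixture at C12 and C13, both of which are excised. H5IO6 in THF–Et2O at 0 °C should then cleave the epoxide through the diol to the aldehyde; if the acetonide is partly lost it is closed again with 2,2-dimethoxypropane and PPTS. The fallback comes back to the route at 3.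

**Further compounds**
F1 | step 9 | 8,17-epoxy-3-(tert-butyldimethylsilyloxy)-13,14,15,16-tetranor-ent-labdan-12-oic acid, epoxide oxygen anti to C20 | OC(=O)C[C@H]1[C@]2(C)CC[C@@H](O[Si](C)(C)C(C)(C)C)C(C)(C)[C@H]2CC[C@@]13CO3
F2 | step 9 | cis-fused 17-hydroxy-12,8-lactone, C8–O syn to C20 | O=C1C[C@H]2[C@]3(C)CC[C@@H](O[Si](C)(C)C(C)(C)C)C(C)(C)[C@H]3CC[C@@]2(CO)O1
F3 | step 9 | 17-methanesulfonate of F2 | O=C1C[C@H]2[C@]3(C)CC[C@@H](O[Si](C)(C)C(C)(C)C)C(C)(C)[C@H]3CC[C@@]2(COS(C)(=O)=O)O1
F4 | step 17 | 8,17-dihydroxy-3-(tert-butyldimethylsilyloxy)-15,16-dinor-ent-labd-13-yne | C#CCC[C@H]1[C@]2(C)CC[C@@H](O[Si](C)(C)C(C)(C)C)C(C)(C)[C@H]2CC[C@]1(O)CO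
F5 | step 17 | 8,17-O-isopropylidene derivative of F4 | C#CCC[C@H]1[C@]2(C)CC[C@@H](O[Si](C)(C)C(C)(C)C)C(C)(C)[C@H]2CC[C@]13COC(C)(C)O3
F6 | step 17 | methyl 8,17-isopropylidenedioxy-3-(tert-butyldimethylsilyloxy)-16-nor-ent-labd-13-yn-15-oate | COC(=O)C#CCC[C@H]1[C@]2(C)CC[C@@H](O[Si](C)(C)C(C)(C)C)C(C)(C)[C@H]2CC[C@]13COC(C)(C)O3
F7 | step 17 | methyl (13Z)-8,17-isopropylidenedioxy-3-(tert-butyldimethylsilyloxy)-ent-labd-13-en-15-oate | C/C(=C/C(=O)OC)CC[C@H]1[C@]2(C)CC[C@@H](O[Si](C)(C)C(C)(C)C)C(C)(C)[C@H]2CC[C@]13COC(C)(C)O3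
F8 | step 17 | (13Z)-8,17-isopropylidenedioxy-3-(tert-butyldimethylsilyloxy)-ent-labd-13-en-15-oic acid | C/C(=C/C(=O)O)CC[C@H]1[C@]2(C)CC[C@@H](O[Si](C)(C)C(C)(C)C)C(C)(C)[C@H]2CC[C@]13COC(C)(C)O3
F9 | step 2 | 12,13-epoxide of 2 (mixture at C12 and C13) | O=C1OC[C@@H](O)C12OC2C[C@H]2[C@]3(C)CC[C@H]4OC(C)(C)OC[C@@]4(C)[C@H]3CCC2=C
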